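**Plan**

1. Cuts: (a) the imidazole ring of the guanine at C8, back to a ring A benzaldehyde and 2,5,6-triaminopyrimidin-4(3H)-one; (b) both piperazine CH2–N bonds, back to the two amide bonds of a diketopiperazine; (c) the benzylic Cβ–aryl bond of ring B (Negishi); (d) ring A itself at C1–C6 and C3–C4.
2. Enabling feature: on ring A the carbon carrying guanine C8 (C1, a carboxyl-level substituent), the phenol carbon (C2) and the carbon carrying the ether oxygen to ring B (C3) are contiguous, and the benzylic CH2 sits at C5. Ring A is therefore a 3-aryloxy-5-alkylsalicylate: C1–C3 plus the carboxyl carbon are a 4-aryloxyacetoacetate, C4–C6 a 2-substituted malondialdehyde.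
3. Forward order: ring A is built with the diaryl ether already in place (steps 1–9), the ring B amino acid is joined (step 10), the 14-membered lactam and then the diketopiperazine are closed (steps 13, 14), all three carbonyl groups are reduced (step 16), and the guanine is annulated last (step 19) before global hydrogenolysis.
4. Stereochemistry: both stereocentres come from the chiral pool and none is created. The ring A arm is L-glutamic acid (its γ-carbon becomes C5 of ring A), the ring B arm is L-serine (as the 3-iodo-L-alanine derivative); both end as the (S,S)-piperazine carbons.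

Key step: step 9

Remark: the silyl enol ethers and the bis(silyloxy)diene are expected as E/Z mixtures and are used as such, because each of these double bonds ends up inside aromatic ring A; the guanine is drawn as its 7H tautomer.

**Route**

Step 1
Reactants: 1 4-bromophenol; 2 methyl 4-chloro-3-oxobutanoate (methyl 4-chloroacetoacetate)
Product: 3 methyl 4-(4-bromophenoxy)-3-oxobutanoate
Conditions: NaH (2.1 equiv), THF, 0 °C → rt; aq. HCl work-up
Reagents that add atoms: none
Why: Williamson ether synthesis: sodium 4-bromophenoxide should displace the primary chloride next to the ketone (an activated SN2 centre) while the second equivalent of NaH holds the β-keto ester as its enolate and so suppresses self-condensation.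

Step 2
Reactants: 3 methyl 4-(4-bromophenoxy)-3-oxobutanoate
Product: 4 methyl 4-(4-bromophenoxy)-3-(trimethylsilyloxy)but-2-enoate
Conditions: Me3SiCl (1.5 equiv), NEt3 (1.6 equiv), toluene, rt
Reagents that add atoms: chlorotrimethylsilane, C[Si](C)(C)Cl
Why: Silyl enol ether formation by soft enolisation: the enolised β-keto ester is O-silylated at the ketone oxygen, the standard first stage towards a 1,3-bis(silyloxy)diene.

Step 3
Reactants: 4 methyl 4-(4-bromophenoxy)-3-(trimethylsilyloxy)but-2-enoate
Product: 5 4-(4-bromophenoxy)-1-methoxy-1,3-bis(trimethylsilyloxy)buta-1,3-diene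
Conditions: LDA (1.3 equiv), THF, −78 °C; then Me3SiCl, −78 → 20 °C
Reagents that add atoms: chlorotrimethylsilane, C[Si](C)(C)Cl
Why: Kinetic γ-deprotonation of the 3-silyloxy-2-enoate with LDA and O-silylation of the dienolate (second silyl enol ether formation) should give the 1,3-bis(silyloxy)-1,3-diene, the aryl bromide being inert to the amide base at −78 °C.

Step 4
Reactants: 6 L-glutamic acid 1-methyl ester
Product: 7 (4S)-5-methoxy-5-oxo-4-phthalimidopentanoic acid
Conditions: phthalic anhydride (1.05 equiv), NEt3 (0.1 equiv), toluene, reflux, Dean–Stark trap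
Reagents that add atoms: phthalic anhydride, O=C1OC(=O)c2ccccc12
Why: N-Phthaloylation by condensation of the amine with the anhydride and thermal imide closure under azeotropic removal of water; an imide nitrogen without N–H cannot add to the later γ-aldehyde (no 5-hydroxyproline), withstands POCl3 and TiCl4, and the α-centre is not enolised under these conditions.

Step 5
Reactants: 7 (4S)-5-methoxy-5-oxo-4-phthalimidopentanoic acid
Product: 9 methyl (2S)-5-oxo-2-phthalimidopentanoate, via acid chloride 8 (not isolated)
Conditions: (COCl)2, DMF (cat.), CH2Cl2, 0 °C → rt; evaporate; then H2 (1 atm), Pd/BaSO4, 2,6-lutidine, THF, rt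
Reagents that add atoms: none
Why: Rosenmund reduction: the γ-acid chloride formed with oxalyl chloride is hydrogenolysed over Pd/BaSO4 moderated by 2,6-lutidine and stops at the aldehyde, leaving methyl ester and imide untouched.

Step 6
Reactants: 9 methyl (2S)-5-oxo-2-phthalimidopentanoate
Product: 10 methyl (2S)-5,5-dimethoxy-2-phthalimidopentanoate
Conditions: HC(OMe)3, MeOH, p-TsOH·H2O (cat.), rt
Reagents that add atoms: trimethyl orthoformate, COC(OC)OC
Why: Acid-catalysed acetalisation with trimethyl orthoformate turns the self-condensing aldehyde into the acetal that serves as enol-ether precursor in the formylation.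

Step 7
Reactants: 10 methyl (2S)-5,5-dimethoxy-2-phthalimidopentanoate
Product: 13 methyl (2S)-4-formyl-5-hydroxy-2-phthalimidopent-4-enoate (enol form of the 2-substituted malondialdehyde), via methoxypropeniminium chloride 11 (not isolated), via dimethylaminoacrolein 12 (not isolated)
Conditions: POCl3 (2.5 equiv), DMF, 0 → 65 °C; then ice–H2O; then 2 M HCl–THF, 45 °C
Reagents that add atoms: N,N-dimethylformamide, CN(C)C=O; water, O
Why: Vilsmeier–Haack–Arnold formylation of an aldehyde acetal: loss of methanol gives the enol ether, which is C-formylated at the former γ-carbon by the chloroiminium salt, and purely acidic hydrolysis of the vinylogous iminium salt and of the vinylogous formamide releases the malondialdehyde as its enol without a basic stage that would open the phthalimide.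

Step 8
Reactants: 13 methyl (2S)-4-formyl-5-hydroxy-2-phthalimidopent-4-enoate
Product: 14 methyl (2S)-4-formyl-2-phthalimido-5-(trimethylsilyloxy)pent-4-enoate
Conditions: Me3SiCl (1.5 equiv), NEt3 (1.6 equiv), toluene, rt
Reagents that add atoms: chlorotrimethylsilane, C[Si](C)(C)Cl
Why: O-Silylation of the acidic enol of a 1,3-dicarbonyl compound (silyl enol ether formation) should give the 3-silyloxy enal used as 1,3-dielectrophile.

Step 9
Reactants: 5 4-(4-bromophenoxy)-1-methoxy-1,3-bis(trimethylsilyloxy)buta-1,3-diene (1.5 equiv); 14 methyl (2S)-4-formyl-2-phthalimido-5-(trimethylsilyloxy)pent-4-enoate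
Product: 15 methyl 3-(4-bromophenoxy)-2-hydroxy-5-[(2S)-3-methoxy-3-oxo-2-phthalimidopropyl]benzoate
Conditions: TiCl4 (1.1 equiv), CH2Cl2, −78 → 20 °C, 20 h; then 10% aq. HCl
Reagents that add atoms: none
Why: TiCl4 activates the silyloxy enal, the terminal diene carbon (the one bearing the aryloxy group) adds to its β-carbon in a vinylogous Mukaiyama addition–elimination that expels the silyloxy group, and the central carbon of the remaining silyl enol ether then attacks the aldehyde, after which loss of water and enolisation aromatise the ring. The closest known reaction type is the TiCl4-mediated formal [3+3] cyclocondensation of 1,3-bis(silyloxy)-1,3-butadienes with 3-silyloxy-2-en-1-ones, which is established for 4-aryloxy dienes and gives 3-aryloxysalicylates. Ring A is closed by a 6-(enolexo)-exo-trig Mukaiyama aldol step that forms C1–C6 after the intermolecular C3–C4 bond. No stereocentre is formed, and the phthalimido ester centre lies two atoms from the reacting carbons and is not enolised under Lewis-acidic, base-free conditions at low temperature. The only selectivity needed is regiochemical and the substrates secure it: both formyl-level carbons of the malondialdehyde unit end as ring CH, so either order of bond formation gives the same 2-hydroxy-3-aryloxy-5-alkylbenzoate, while in the diene the ester-flanked carbon can only become C1 and the aryloxy carbon C3.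

Step 10
Reactants: 15 methyl 3-(4-bromophenoxy)-2-hydroxy-5-[(2S)-3-methoxy-3-oxo-2-phthalimidopropyl]benzoate; 16 benzyl (2R)-2-(tert-butoxycarbonylamino)-3-iodopropanoate (N-Boc-3-iodo-L-alanine benzyl ester; 2.5 equiv)
Product: 18 methyl 3-{4-[(2S)-3-(benzyloxy)-2-(tert-butoxycarbonylamino)-3-oxopropyl]phenoxy}-2-hydroxy-5-[(2S)-3-methoxy-3-oxo-2-phthalimidopropyl]benzoate, via alkylzinc iodide 17 (not isolated)
Conditions: 16, Zn dust, I2 (cat.), DMF, rt; then 15, Pd2(dba)3 (2.5 mol%), SPhos (5 mol%), DMF, 50 °C
Reagents that add atoms: none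
Why: Negishi coupling: zinc insertion into the iodide gives the serine-derived alkylzinc iodide, stabilised against β-elimination by internal carbonyl coordination, which transmetallates to the arylpalladium bromide formed from the SPhos-ligated zerovalent palladium catalyst; the stereocentre is not involved and stays L, and the excess of zinc reagent allows for the hydrogen-bonded phenol.

Step 11
Reactants: 18 (as named in step 10)
Product: 19 methyl 5-[(2S)-2-amino-3-methoxy-3-oxopropyl]-3-{4-[(2S)-3-(benzyloxy)-2-(tert-butoxycarbonylamino)-3-oxopropyl]phenoxy}-2-hydroxybenzoate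
Conditions: N2H4·H2O (1.5 equiv), MeOH–THF, 0 °C → rt
Reagents that add atoms: none
Why: Hydrazinolysis of the phthalimide (Ing–Manske reaction): hydrazine attacks the imide far faster than the methyl and benzyl esters at room temperature and phthalhydrazide is expelled.

Step 12
Reactants: 19 (as named in step 11)
Product: 20 (2S)-3-(4-{5-[(2S)-2-amino-3-methoxy-3-oxopropyl]-2-hydroxy-3-(methoxycarbonyl)phenoxy}phenyl)-2-(tert-butoxycarbonylamino)propanoic acid
Conditions: H2 (1 atm), Pd/C, THF–H2O, rt
Reagents that add atoms: none
Why: Hydrogenolysis of the benzyl ester over Pd/C should free the ring B carboxylic acid without touching methyl esters, Boc group or diaryl ether.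

Step 13
Reactants: 20 (as named in step 12)
Product: 21 14-membered macrolactam (amide from the ring B carboxyl to the ring A amino nitrogen; NHBoc arm and CO2Me arm both S; CO2Me at C1 and OH at C2 of ring A)
Conditions: FDPP (2 equiv), iPr2NEt (4 equiv), DMF (0.5 mM), rt
Reagents that add atoms: none
Why: Macrolactamisation at high dilution: FDPP converts the urethane-protected acid (no oxazolone racemisation) into its pentafluorophenyl ester, which the primary amine attacks intramolecularly to close the 14-membered lactam; a phosphinate reagent cannot cap the amine as a guanidine and the hindered hydrogen-bonded phenol is not acylated.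

Step 14
Reactants: 21 14-membered macrolactam
Product: 23 bridged diketopiperazine [(3S,6S)-piperazine-2,5-dione whose two CH2 arms are joined through ring B (para) and the ether oxygen to C3 and C5 of ring A; CO2Me at C1 and OH at C2 of ring A], via ammonium trifluoroacetate 22 (not isolated)
Conditions: TFA–CH2Cl2 (1:3), rt; evaporate; then NEt3 (5 equiv), 2-butanol–toluene (1:1), 90 °C
Reagents that add atoms: none
Why: Boc acidolysis followed by diketopiperazine formation from the resulting dipeptide methyl ester (intramolecular aminolysis, 6-exo-trig), a closure that is normally spontaneous for dipeptide esters and that here joins two arms held on the same face by the L,L configuration.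

Step 15
Reactants: 23 bridged diketopiperazine
Product: 24 O-benzyl ether of 23 (benzyloxy at C2 of ring A)
Conditions: BnBr (1.3 equiv), K2CO3 (2 equiv), DMF, 40 °C
Reagents that add atoms: benzyl bromide, BrCc1ccccc1
Why: Williamson O-benzylation: K2CO3 deprotonates only the phenol (not the lactam N–H groups), and the benzyl ether shields the electron-rich phenol from the later oxidations.

Step 16
Reactants: 24 O-benzyl diketopiperazine
Product: 25 bridged (2S,5S)-piperazine with benzyloxy at C2 and hydroxymethyl at C1 of ring A
Conditions: LiAlH4 (10 equiv), THF, reflux; then H2O/aq. NaOH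
Reagents that add atoms: none
Why: Hydride reduction with LiAlH4 converts both lactams into amines (diketopiperazine to piperazine) and the benzoate into the benzylic alcohol in one operation; the stereocentres are not enolised and a trans isomer could not span the bridge.

Step 17
Reactants: 25 bridged piperazine benzylic alcohol
Product: 26 N,N'-bis(benzyloxycarbonyl) derivative of 25
Conditions: CbzCl (2.5 equiv), NaHCO3, THF–H2O (1:1), 0 °C → rt
Reagents that add atoms: benzyl chloroformate, O=C(Cl)OCc1ccccc1
Why: Schotten–Baumann carbamoylation of the two secondary amines with benzyl chloroformate; in aqueous bicarbonate the benzylic alcohol is not acylated.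

Step 18
Reactants: 26 bis-carbamate benzylic alcohol
Product: 27 corresponding ring A benzaldehyde (CHO at C1; benzyloxy at C2)
Conditions: MnO2 (activated, 15 equiv), CH2Cl2, rt
Reagents that add atoms: none
Why: MnO2 oxidation, selective for the benzylic alcohol, should stop at the aldehyde and leave carbamates and benzyl ether untouched.

Step 19
Reactants: 27 ring A benzaldehyde; 28 2,5,6-triaminopyrimidin-4(3H)-one sulfate (1.3 equiv)
Product: 30 O-benzyl-N,N'-bis(benzyloxycarbonyl)guanipiperazine A, via Schiff base 29 (not isolated)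
Conditions: NaOAc (2.6 equiv), DMSO, 70 °C; then FeCl3 (10 mol%), O2 (1 atm), 90 °C
Reagents that add atoms: none
Why: Traube-type purine synthesis in its aldehyde variant: the most nucleophilic 5-amino group forms the Schiff base, the 6-amino group adds to the azomethine carbon (5-endo-trig) and iron-catalysed aerobic dehydrogenation of the 7,8-dihydropurine aromatises the imidazole ring to the 8-arylguanine.

Step 20
Reactants: 30 O-benzyl-N,N'-bis(benzyloxycarbonyl)guanipiperazine A
Product: 31 guanipiperazine A
Conditions: H2 (1 atm), Pd(OH)2/C, DMF–EtOH (1:1), rt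
Reagents that add atoms: none
Why: Catalytic hydrogenolysis removes the benzyl ether and both benzyl carbamates (as toluene and CO2) in one operation, the purine, diaryl ether and stereocentres being inert to H2/Pd.

**Compound list**

1 | 4-bromophenol | Oc1ccc(Br)cc1 | starting material
2 | methyl 4-chloro-3-oxobutanoate | COC(=O)CC(=O)CCl | starting material
3 | methyl 4-(4-bromophenoxy)-3-oxobutanoate | COC(=O)CC(=O)COc1ccc(Br)cc1 | intermediate
4 | methyl 4-(4-bromophenoxy)-3-(trimethylsilyloxy)but-2-enoate | COC(=O)C=C(COc1ccc(Br)cc1)O[Si](C)(C)C | intermediate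
5 | 4-(4-bromophenoxy)-1-methoxy-1,3-bis(trimethylsilyloxy)buta-1,3-diene | COC(O[Si](C)(C)C)=CC(O[Si](C)(C)C)=COc1ccc(Br)cc1 | intermediate
6 | L-glutamic acid 1-methyl ester, (4S)-4-amino-5-methoxy-5-oxopentanoic acid | COC(=O)[C@@H](N)CCC(=O)O | starting material
7 | (4S)-5-methoxy-5-oxo-4-phthalimidopentanoic acid | COC(=O)[C@H](CCC(=O)O)N1C(=O)c2ccccc2C1=O | intermediate
8 | methyl (2S)-5-chloro-5-oxo-2-phthalimidopentanoate (acid chloride, not isolated) | COC(=O)[C@H](CCC(=O)Cl)N1C(=O)c2ccccc2C1=O | intermediate
9 | methyl (2S)-5-oxo-2-phthalimidopentanoate | COC(=O)[C@H](CCC=O)N1C(=O)c2ccccc2C1=O | intermediate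
10 | methyl (2S)-5,5-dimethoxy-2-phthalimidopentanoate | COC(=O)[C@H](CCC(OC)OC)N1C(=O)c2ccccc2C1=O | intermediate
11 | N-[(4S)-5-methoxy-2-(methoxymethylidene)-5-oxo-4-phthalimidopentylidene]-N-methylmethanaminium chloride (not isolated) | COC(=O)[C@H](CC(C=[N+](C)C)=COC)N1C(=O)c2ccccc2C1=O.[Cl-] | intermediate
12 | methyl (2S)-5-(dimethylamino)-4-formyl-2-phthalimidopent-4-enoate (not isolated) | COC(=O)[C@H](CC(C=O)=CN(C)C)N1C(=O)c2ccccc2C1=O | intermediate
13 | methyl (2S)-4-formyl-5-hydroxy-2-phthalimidopent-4-enoate (malondialdehyde enol) | COC(=O)[C@H](CC(C=O)=CO)N1C(=O)c2ccccc2C1=O | intermediate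
14 | methyl (2S)-4-formyl-2-phthalimido-5-(trimethylsilyloxy)pent-4-enoate | COC(=O)[C@H](CC(C=O)=CO[Si](C)(C)C)N1C(=O)c2ccccc2C1=O | intermediate
15 | methyl 3-(4-bromophenoxy)-2-hydroxy-5-[(2S)-3-methoxy-3-oxo-2-phthalimidopropyl]benzoate | COC(=O)c1cc(C[C@H](N2C(=O)c3ccccc3C2=O)C(=O)OC)cc(Oc2ccc(Br)cc2)c1O | intermediate
16 | benzyl (2R)-2-(tert-butoxycarbonylamino)-3-iodopropanoate (N-Boc-3-iodo-L-alanine benzyl ester) | CC(C)(C)OC(=O)N[C@@H](CI)C(=O)OCc1ccccc1 | starting material
17 | [(2R)-3-(benzyloxy)-2-(tert-butoxycarbonylamino)-3-oxopropyl]zinc iodide (not isolated) | CC(C)(C)OC(=O)N[C@@H](C[Zn]I)C(=O)OCc1ccccc1 | intermediate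
18 | methyl 3-{4-[(2S)-3-(benzyloxy)-2-(tert-butoxycarbonylamino)-3-oxopropyl]phenoxy}-2-hydroxy-5-[(2S)-3-methoxy-3-oxo-2-phthalimidopropyl]benzoate | COC(=O)c1cc(C[C@H](N2C(=O)c3ccccc3C2=O)C(=O)OC)cc(Oc2ccc(C[C@H](NC(=O)OC(C)(C)C)C(=O)OCc3ccccc3)cc2)c1O | intermediate
19 | methyl 5-[(2S)-2-amino-3-methoxy-3-oxopropyl]-3-{4-[(2S)-3-(benzyloxy)-2-(tert-butoxycarbonylamino)-3-oxopropyl]phenoxy}-2-hydroxybenzoate | COC(=O)c1cc(C[C@H](N)C(=O)OC)cc(Oc2ccc(C[C@H](NC(=O)OC(C)(C)C)C(=O)OCc3ccccc3)cc2)c1O | intermediate
20 | (2S)-3-(4-{5-[(2S)-2-amino-3-methoxy-3-oxopropyl]-2-hydroxy-3-(methoxycarbonyl)phenoxy}phenyl)-2-(tert-butoxycarbonylamino)propanoic acid | COC(=O)c1cc(C[C@H](N)C(=O)OC)cc(Oc2ccc(C[C@H](NC(=O)OC(C)(C)C)C(=O)O)cc2)c1O | intermediate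
21 | 14-membered macrolactam: ring A C3–C5, its benzylic CH2, the ring A α-carbon (S, CO2Me), N–H, C=O, the ring B α-carbon (S, NHBoc), its benzylic CH2, ring B (para) and the ether oxygen; CO2Me at C1 and OH at C2 of ring A | COC(=O)c1cc2cc(c1O)Oc1ccc(cc1)C[C@H](NC(=O)OC(C)(C)C)C(=O)N[C@@H](C2)C(=O)OC | intermediate
22 | Boc-free macrolactam as ammonium trifluoroacetate (not isolated) | COC(=O)c1cc2cc(c1O)Oc1ccc(cc1)C[C@H]([NH3+])C(=O)N[C@@H](C2)C(=O)OC.[O-]C(=O)C(F)(F)F | intermediate
23 | bridged (3S,6S)-diketopiperazine with CO2Me at C1 and OH at C2 of ring A | COC(=O)c1cc2cc(c1O)Oc1ccc(cc1)C[C@H]1C(=O)N[C@@H](C2)C(=O)N1 | intermediate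
24 | O-benzyl ether of 23 | COC(=O)c1cc2cc(c1OCc1ccccc1)Oc1ccc(cc1)C[C@H]1C(=O)N[C@@H](C2)C(=O)N1 | intermediate
25 | bridged (2S,5S)-piperazine with benzyloxy at C2 and hydroxymethyl at C1 of ring A | OCc1cc2cc(c1OCc1ccccc1)Oc1ccc(cc1)C[C@H]1CN[C@@H](C2)CN1 | intermediate
26 | N,N'-bis(benzyloxycarbonyl) derivative of 25 | OCc1cc2cc(c1OCc1ccccc1)Oc1ccc(cc1)C[C@H]1CN(C(=O)OCc3ccccc3)[C@@H](C2)CN1C(=O)OCc1ccccc1 | intermediate
27 | ring A benzaldehyde corresponding to 26 | O=Cc1cc2cc(c1OCc1ccccc1)Oc1ccc(cc1)C[C@H]1CN(C(=O)OCc3ccccc3)[C@@H](C2)CN1C(=O)OCc1ccccc1 | intermediate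
28 | 2,5,6-triaminopyrimidin-4(3H)-one sulfate | Nc1nc(N)c(N)c(=O)[nH]1.OS(=O)(=O)O | starting material
29 | Schiff base of 27 at the 5-amino group of the triaminopyrimidinone (not isolated) | Nc1nc(N)c(N=Cc2cc3cc(c2OCc2ccccc2)Oc2ccc(cc2)C[C@H]2CN(C(=O)OCc4ccccc4)[C@@H](C3)CN2C(=O)OCc2ccccc2)c(=O)[nH]1 | intermediate
30 | O-benzyl-N,N'-bis(benzyloxycarbonyl)guanipiperazine A | Nc1nc2nc(-c3cc4cc(c3OCc3ccccc3)Oc3ccc(cc3)C[C@H]3CN(C(=O)OCc5ccccc5)[C@@H](C4)CN3C(=O)OCc3ccccc3)[nH]c2c(=O)[nH]1 | intermediate
31 | guanipiperazine A | Nc1nc2nc(-c3cc4cc(c3O)Oc3ccc(cc3)C[C@H]3CN[C@H](CN3)C4)[nH]c2c(=O)[nH]1 | target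

**Step count**

Total: 20 steps. Longest linear sequence: 17 steps (from 6 through steps 4–20).

**Steps most likely to fail**

Step 13 (macrolactamisation). Cyclodimerisation and oligomerisation may outrun ring closure, because a secondary amide has to form inside the short six-atom bridge of a strained 14-membered meta,para-cyclophane. The fallback is a ring contraction through a larger, unstrained ring; it sets out from 19 and returns at 22. Reductive amination of 19 with 2-hydroxy-4-methoxybenzaldehyde (NaBH(OAc)3, 1,2-dichloroethane) should give the N-(2-hydroxy-4-methoxybenzyl) amine F1. Hydrogenolysis of its benzyl ester (H2, Pd/C) gives the N-(2-hydroxy-4-methoxybenzyl) amino acid F2. Activation at high dilution (FDPP, iPr2NEt, DMF) first esterifies the auxiliary phenol to the 18-membered lactone F3 (not isolated), which contracts by O-to-N acyl shift through a six-membered transition state to the N-(2-hydroxy-4-methoxybenzyl) macrolactam F4. TFA with Et3SiH removes the Boc group and the auxiliary together and delivers 22, which is cyclised as in the second stage of step 14.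

Step 14 (transannular diketopiperazine closure). The cyclophane may hold the lactam amide trans, so that the amine cannot reach the ester; forcing the closure thermally then invites epimerisation and intermolecular aminolysis. The fallback passes through a piperazin-2-one instead of a diketopiperazine; it sets out from 21 and returns at 26. Thionation of the ring amide (Lawesson's reagent, THF, 60 °C) should give the thiolactam F5, and desulfurisation (NiCl2·6H2O, NaBH4, MeOH–THF, 0 °C) the flexible 14-membered cyclic secondary amine F6. TFA removes the Boc group to give the diamine bis(trifluoroacetate) F7 (not isolated), and NEt3 in MeOH at 50 °C lets the primary amine close onto the methyl ester in an unconstrained 6-exo-trig lactamisation to the bridged piperazin-2-one F8. LiAlH4 (THF, reflux) reduces lactam and benzoate to the piperazine phenol alcohol F9. CbzCl/NaHCO3 gives the bis-carbamate phenol F10, and BnBr/K2CO3 (DMF) benzylates its phenol to give 26.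

Step 9 (cyclocondensation). Desilylation or oligomerisation of the silyloxy enal by TiCl4 and hydrolysis of the diene may outpace the second C–C bond formation, leaving open-chain mono-adducts. The fallback condenses the unsilylated partners under amine catalysis; it sets out from 3 and 13 and returns at 15, and makes no compound outside the list (F0). β-Keto ester 3 and malondialdehyde 13 are heated with piperidinium acetate (20 mol%) in toluene with removal of water. Knoevenagel condensation at C2 of the keto ester, then intramolecular aldol condensation of the aryloxy-activated C4 methylene with the second formyl group and tautomerisation, forms the same C1–C6 and C3–C4 bonds. This is the classical base-mediated phenol synthesis from malondialdehydes and ketones with two acidic α-methylene groups.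

Further compounds
F1 | step 13 | methyl 3-{4-[(2S)-3-(benzyloxy)-2-(tert-butoxycarbonylamino)-3-oxopropyl]phenoxy}-2-hydroxy-5-{(2S)-2-[(2-hydroxy-4-methoxybenzyl)amino]-3-methoxy-3-oxopropyl}benzoate | COC(=O)c1cc(C[C@H](NCc2ccc(OC)cc2O)C(=O)OC)cc(Oc2ccc(C[C@H](NC(=O)OC(C)(C)C)C(=O)OCc3ccccc3)cc2)c1O
F2 | step 13 | ring B carboxylic acid of F1 (benzyl ester cleaved) | COC(=O)c1cc(C[C@H](NCc2ccc(OC)cc2O)C(=O)OC)cc(Oc2ccc(C[C@H](NC(=O)OC(C)(C)C)C(=O)O)cc2)c1O
F3 | step 13 | 18-membered lactone (ring B carboxyl esterified with the auxiliary phenol; not isolated) | COC(=O)c1cc2cc(c1O)Oc1ccc(cc1)C[C@H](NC(=O)OC(C)(C)C)C(=O)Oc1cc(OC)ccc1CN[C@@H](C2)C(=O)OC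
F4 | step 13 | N-(2-hydroxy-4-methoxybenzyl) derivative of macrolactam 21 | COC(=O)c1cc2cc(c1O)Oc1ccc(cc1)C[C@H](NC(=O)OC(C)(C)C)C(=O)N(Cc1ccc(OC)cc1O)[C@@H](C2)C(=O)OC
F5 | step 14 | thiolactam of 21 (C=S in place of the ring amide C=O) | COC(=O)c1cc2cc(c1O)Oc1ccc(cc1)C[C@H](NC(=O)OC(C)(C)C)C(=S)N[C@@H](C2)C(=O)OC
F6 | step 14 | 14-membered cyclic secondary amine (CH2 in place of the ring amide C=O of 21) | COC(=O)c1cc2cc(c1O)Oc1ccc(cc1)C[C@H](NC(=O)OC(C)(C)C)CN[C@@H](C2)C(=O)OC
F7 | step 14 | Boc-free diamine of F6 as bis(trifluoroacetate) (not isolated) | COC(=O)c1cc2cc(c1O)Oc1ccc(cc1)C[C@H](N)CN[C@@H](C2)C(=O)OC.OC(=O)C(F)(F)F.OC(=O)C(F)(F)F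
F8 | step 14 | bridged (3S,6S)-piperazin-2-one with CO2Me at C1 and OH at C2 of ring A | COC(=O)c1cc2cc(c1O)Oc1ccc(cc1)C[C@H]1CN[C@@H](C2)C(=O)N1
F9 | step 14 | bridged (2S,5S)-piperazine with free OH at C2 and hydroxymethyl at C1 of ring A | OCc1cc2cc(c1O)Oc1ccc(cc1)C[C@H]1CN[C@@H](C2)CN1
F10 | step 14 | N,N'-bis(benzyloxycarbonyl) derivative of F9 | OCc1cc2cc(c1O)Oc1ccc(cc1)C[C@H]1CN(C(=O)OCc3ccccc3)[C@@H](C2)CN1C(=O)OCc1ccccc1
F0 | step 9 | none | none
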